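## Retrosynthetic overview

1. The 42-membered macrolactone is the last ring formed, by ring-closing metathesis at C12=C13 of an ester-linked diene; the O41–C1 ester is made earlier by Yamaguchi esterification, and global deprotection ends the route.
2. C26–C27 is cut by a 1,5-anti boron aldol (methyl ketone 55, C13–C26, plus aldehyde 39) followed by a 1,3-anti reduction for C25.
3. Aldehyde 39 comes from C38=C39 cross-metathesis of a C27–C38 vinyl dioxane (statin chiral-pool acetonide, syn,syn titanium aldol, anti reduction) with lactone alcohol 7, then acylation with the C1–C12 acid 20 (citronellene, vinyl-ketone aldol/in situ reduction, B-alkyl Suzuki).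
4. Ketone 55 comes from 2-deoxy-D-ribose (C21–C25) by Wittig, Crimmins aldol, Wittig, Wacker and Brown crotylation.
5. Ring order: γ-butyrolactone (step 1), then protecting dioxane/dioxolane rings, then the macrocycle (step 37).

Assumption: catalogue compounds 22, 28, 43, 46 and 50 are bought; for fragments named with target numbering every stereocentre has the arrangement it has in 60, and the SMILES is authoritative.

## Route

Step 1
Reactants: 1 methyl 4-oxobutanoate; 2 (E)-but-2-ene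
Product: 4 (5S)-5-[(2R)-but-3-en-2-yl]oxolan-2-one, via hydroxy ester 3 (not isolated)
Conditions: 2, KOtBu, n-BuLi, THF, −78 to −45 °C; (+)-Ipc2BOMe, −78 °C; BF3·OEt2; 1, −78 °C; NaOH, H2O2, 0 °C; then TsOH (cat.), CH2Cl2, rt
Reagents that add atoms: none
Why: Brown (E)-crotylboration through a chair transition state gives the anti homoallylic alcohol with reagent-controlled C43/C42 configuration, and the γ-hydroxy ester lactonises under acid.

Step 2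
Reactants: 4 (5S)-5-[(2R)-but-3-en-2-yl]oxolan-2-one
Product: 5 (2S)-2-[(2S)-5-oxooxolan-2-yl]propanal
Conditions: O3, CH2Cl2, −78 °C; PPh3, −78 °C to rt; used crude
Reagents that add atoms: ozone, [O-][O+]=O
Why: Ozonolysis with reductive work-up cleaves the only alkene; the lactone is inert and crude use avoids epimerisation at C42.

Step 3
Reactants: 5 (2S)-2-[(2S)-5-oxooxolan-2-yl]propanal; 6 allylmagnesium bromide
Product: 7 (5S)-5-[(2R,3S)-3-hydroxyhex-5-en-2-yl]oxolan-2-one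
Conditions: 6, (−)-Ipc2BOMe, Et2O, 0 °C to rt; 5, −78 °C; NaHCO3 (aq.), H2O2, 0 °C
Reagents that add atoms: none
Why: Brown allylboration sets C41; the reagent's facial preference matches the Felkin–Anh and 1,3-anti bias of the α-methyl-β-acyloxy aldehyde.

Step 4
Reactants: 8 (S)-β-citronellene
Product: 9 (4S)-4-methylhex-5-enal
Conditions: O3 (1 equiv), CH2Cl2/MeOH, −78 °C; Me2S
Reagents that add atoms: ozone, [O-][O+]=O
Why: Chemoselective ozonolysis, since the electron-rich trisubstituted alkene reacts much faster than the vinyl group; C6 comes from the chiral pool.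

Step 5
Reactants: 9 (4S)-4-methylhex-5-enal; 10 ethyl 2-(triphenyl-λ5-phosphanylidene)propanoate
Product: 11 ethyl (2E,6S)-2,6-dimethylocta-2,7-dienoate
Conditions: CH2Cl2, 40 °C
Reagents that add atoms: none
Why: Wittig olefination with a stabilised ylide gives the (E)-trisubstituted enoate (C2=C3).

Step 6
Reactants: 11 ethyl (2E,6S)-2,6-dimethylocta-2,7-dienoate
Product: 12 ethyl (2E,6S)-2,6-dimethyl-7-oxohept-2-enoate
Conditions: OsO4 (2 mol %), NaIO4, 2,6-lutidine, dioxane/H2O, rt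
Reagents that add atoms: sodium periodate, [Na+].[O-]I(=O)(=O)=O
Why: Lemieux–Johnson cleavage takes the monosubstituted alkene; the electron-poor trisubstituted enoate is dihydroxylated far more slowly.

Step 7
Reactants: 12 ethyl (2E,6S)-2,6-dimethyl-7-oxohept-2-enoate; 13 pent-1-en-3-one
Product: 15 ethyl (2E,6S,7R,8S,9S)-7,9-dihydroxy-2,6,8-trimethylundeca-2,10-dienoate, via boron aldolate 14 (not isolated)
Conditions: 13, Cy2BCl, Et3N, Et2O, −78 to 0 °C; 12, −78 to −25 °C; LiBH4, −78 °C; then MeOH, pH 7 buffer, H2O2, 0 °C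
Reagents that add atoms: none
Why: The (E)-enol borinate (only the ethyl side can enolise) gives an anti boron aldol with Felkin–Anh addition to the α-methyl aldehyde (C7, C8), and hydride attack on the cyclic boron aldolate gives the 7,9-syn diol (C9).

Step 8
Reactants: 15 ethyl (2E,6S,7R,8S,9S)-7,9-dihydroxy-2,6,8-trimethylundeca-2,10-dienoate
Product: 16 ethyl (2E,6S)-6-[(4R,5S,6S)-6-ethenyl-2,2,5-trimethyl-1,3-dioxan-4-yl]-2-methylhept-2-enoate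
Conditions: 2,2-dimethoxypropane, PPTS, CH2Cl2, rt
Reagents that add atoms: 2,2-dimethoxypropane, COC(C)(C)OC
Why: Acid-catalysed transketalisation protects the syn-1,3-diol as its acetonide.

Step 9
Reactants: 16 ethyl (2E,6S)-6-[(4R,5S,6S)-6-ethenyl-2,2,5-trimethyl-1,3-dioxan-4-yl]-2-methylhept-2-enoate; 17 bromoethene
Product: 19 ethyl (2E,6S)-6-[(4R,5S,6S)-6-(but-3-en-1-yl)-2,2,5-trimethyl-1,3-dioxan-4-yl]-2-methylhept-2-enoate, via alkylborane 18 (not isolated)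
Conditions: 9-BBN-H dimer, THF, 0 °C to rt; then 17, Pd(dppf)Cl2 (5 mol %), K3PO4 (aq.), DMF, rt
Reagents that add atoms: none
Why: 9-BBN hydroborates only the terminal vinyl group, and B-alkyl Suzuki–Miyaura coupling with vinyl bromide extends it to the butenyl chain (C10–C12).

Step 10
Reactants: 19 ethyl (2E,6S)-6-[(4R,5S,6S)-6-(but-3-en-1-yl)-2,2,5-trimethyl-1,3-dioxan-4-yl]-2-methylhept-2-enoate
Product: 20 (2E,6S)-6-[(4R,5S,6S)-6-(but-3-en-1-yl)-2,2,5-trimethyl-1,3-dioxan-4-yl]-2-methylhept-2-enoic acid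
Conditions: LiOH, THF/MeOH/H2O, 40 °C; HCl (aq.) to pH 4, 0 °C
Reagents that add atoms: lithium hydroxide, [Li+].[OH-]
Why: Saponification of the ethyl ester; acetonide and alkenes are inert to hydroxide.

Step 11
Reactants: 21 (4R)-4-benzyl-3-propanoyl-1,3-oxazolidin-2-one; 22 3-[(4-methoxybenzyl)oxy]propanal
Product: 23 (4R)-4-benzyl-3-[(2R,3S)-3-hydroxy-5-[(4-methoxybenzyl)oxy]-2-methylpentanoyl]-1,3-oxazolidin-2-one
Conditions: 21, Bu2BOTf, Et3N, CH2Cl2, −78 to 0 °C; 22, −78 to 0 °C; pH 7 buffer, MeOH, H2O2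
Reagents that add atoms: none
Why: Evans syn aldol via the (Z)-boron enolate and a Zimmerman–Traxler transition state; the (R)-auxiliary sets C30 and C29.

Step 12
Reactants: 23 (4R)-4-benzyl-3-[(2R,3S)-3-hydroxy-5-[(4-methoxybenzyl)oxy]-2-methylpentanoyl]-1,3-oxazolidin-2-one
Product: 24 (2R,3S)-3-hydroxy-N-methoxy-5-[(4-methoxybenzyl)oxy]-N,2-dimethylpentanamide
Conditions: MeNHOMe·HCl, Me3Al, CH2Cl2, −10 °C to rt; aq. potassium sodium tartrate
Reagents that add atoms: N,O-dimethylhydroxylamine hydrochloride, CNOC.Cl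
Why: Aluminium-amide transamidation displaces the auxiliary to give the Weinreb amide without epimerisation.

Step 13
Reactants: 24 (2R,3S)-3-hydroxy-N-methoxy-5-[(4-methoxybenzyl)oxy]-N,2-dimethylpentanamide
Product: 25 (2R,3S)-3-[(tert-butyldimethylsilyl)oxy]-N-methoxy-5-[(4-methoxybenzyl)oxy]-N,2-dimethylpentanamide
Conditions: TBSOTf, 2,6-lutidine, CH2Cl2, −78 to 0 °C
Reagents that add atoms: tert-butyldimethylsilyl trifluoromethanesulfonate, CC(C)(C)[Si](C)(C)OS(=O)(=O)C(F)(F)F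
Why: Silylation of the secondary alcohol; a non-chelating β-silyloxy group is wanted for the later titanium aldol.

Step 14
Reactants: 25 (2R,3S)-3-[(tert-butyldimethylsilyl)oxy]-N-methoxy-5-[(4-methoxybenzyl)oxy]-N,2-dimethylpentanamide; 26 ethylmagnesium bromide
Product: 27 (4R,5S)-5-[(tert-butyldimethylsilyl)oxy]-7-[(4-methoxybenzyl)oxy]-4-methylheptan-3-one
Conditions: 26, THF, 0 °C; NH4Cl (aq.)
Reagents that add atoms: none
Why: Grignard addition to the Weinreb amide stops at the ketone through the chelated tetrahedral intermediate.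

Step 15
Reactants: 28 tert-butyl 2-[(4R,6S)-6-formyl-2,2-dimethyl-1,3-dioxan-4-yl]acetate; 29 methyltriphenylphosphonium bromide
Product: 30 tert-butyl 2-[(4R,6S)-6-ethenyl-2,2-dimethyl-1,3-dioxan-4-yl]acetate
Conditions: 29, KOtBu, THF, 0 °C; 28, 0 °C to rt
Reagents that add atoms: none
Why: Wittig methylenation of the chiral-pool aldehyde, which already carries C35 and C37 as the syn acetonide.

Step 16
Reactants: 30 tert-butyl 2-[(4R,6S)-6-ethenyl-2,2-dimethyl-1,3-dioxan-4-yl]acetate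
Product: 31 2-[(4R,6S)-6-ethenyl-2,2-dimethyl-1,3-dioxan-4-yl]acetaldehyde
Conditions: iBu2AlH (1.1 equiv), CH2Cl2, −78 °C; MeOH, aq. potassium sodium tartrate
Reagents that add atoms: none
Why: Partial ester reduction; the tetrahedral aluminate of the hindered tert-butyl ester survives at −78 °C and gives the aldehyde on work-up.

Step 17
Reactants: 27 (4R,5S)-5-[(tert-butyldimethylsilyl)oxy]-7-[(4-methoxybenzyl)oxy]-4-methylheptan-3-one; 31 2-[(4R,6S)-6-ethenyl-2,2-dimethyl-1,3-dioxan-4-yl]acetaldehyde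
Product: 32 C27–C38 aldol adduct (27-O-PMB, 29-O-TBS, 30-Me, 31-oxo, 32-Me, 33-OH, 35,37-O-isopropylidene, C37 vinyl)
Conditions: 27, TiCl4, iPr2NEt, CH2Cl2, −78 °C; 31, −78 °C; NH4Cl (aq.)
Reagents that add atoms: none
Why: Titanium (Z)-enolate aldol gives the syn adduct (C32, C33), and the α-methyl stereocentre of the ketone directs the 30,32-syn relationship.

Step 18
Reactants: 32 C27–C38 aldol adduct
Product: 33 C27–C38 31,33-anti diol
Conditions: Me4NBH(OAc)3, MeCN/AcOH 1:1, −30 °C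
Reagents that add atoms: none
Why: Evans–Saksena reduction; intramolecular hydride delivery from the C33 alkoxyborohydride gives the 1,3-anti diol (C31).

Step 19
Reactants: 33 C27–C38 31,33-anti diol
Product: 34 C27–C38 tris-TBS ether
Conditions: TBSOTf, 2,6-lutidine, CH2Cl2, 0 °C
Reagents that add atoms: tert-butyldimethylsilyl trifluoromethanesulfonate, CC(C)(C)[Si](C)(C)OS(=O)(=O)C(F)(F)F
Why: Bis-silylation under non-equilibrating conditions avoids acetal migration onto the existing acetonide.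

Step 20
Reactants: 34 C27–C38 tris-TBS ether; 7 (5S)-5-[(2R,3S)-3-hydroxyhex-5-en-2-yl]oxolan-2-one
Product: 35 C27–C46 alcohol with (38E)-alkene
Conditions: 7 (3 equiv), second-generation Hoveyda–Grubbs catalyst [RuCl2(=CH-C6H4-2-OiPr)(H2IMes)] (10 mol %), CH2Cl2, 40 °C
Reagents that add atoms: none
Why: Olefin cross-metathesis between the slowly dimerising allylic-oxygenated vinyl group and an excess of the unhindered allyl partner gives the thermodynamic E-alkene.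

Step 21
Reactants: 35 C27–C46 alcohol; 20 (2E,6S)-6-[(4R,5S,6S)-6-(but-3-en-1-yl)-2,2,5-trimethyl-1,3-dioxan-4-yl]-2-methylhept-2-enoic acid
Product: 37 O41 ester of 35 with acid 20, via mixed anhydride 36 (not isolated)
Conditions: 20, 2,4,6-trichlorobenzoyl chloride, Et3N, THF, rt; then 35, DMAP, toluene, rt
Reagents that add atoms: none
Why: Yamaguchi esterification acylates the only free hydroxyl (O41) with the hindered enoic acid.

Step 22
Reactants: 37 O41 ester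
Product: 38 C27 primary alcohol
Conditions: DDQ, CH2Cl2/pH 7 buffer 10:1, 0 °C
Reagents that add atoms: none
Why: Oxidative cleavage of the electron-rich PMB ether leaves silyl ethers, acetonides, esters and alkenes untouched.

Step 23
Reactants: 38 C27 primary alcohol
Product: 39 C27 aldehyde
Conditions: Dess–Martin periodinane, NaHCO3, CH2Cl2, rt
Reagents that add atoms: none
Why: Buffered Dess–Martin oxidation gives the β-silyloxy aldehyde without elimination.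

Step 24
Reactants: 40 2-deoxy-D-ribose
Product: 41 3,4-O-isopropylidene-2-deoxy-D-erythro-pentopyranose
Conditions: 2-methoxypropene, PPTS, DMF, 0 °C to rt
Reagents that add atoms: 2-methoxypropene, COC(C)=C
Why: Kinetic acetonide formation on the cis-3,4-diol of the pyranose; C22 and C23 come from the chiral pool.

Step 25
Reactants: 41 3,4-O-isopropylidene-2-deoxy-D-erythro-pentopyranose; 29 methyltriphenylphosphonium bromide
Product: 42 [(4R,5S)-2,2-dimethyl-5-(prop-2-en-1-yl)-1,3-dioxolan-4-yl]methanol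
Conditions: 29 (3 equiv), KOtBu, THF, 0 °C; 41, rt to 50 °C
Reagents that add atoms: none
Why: Wittig methylenation of the open-chain aldehyde in equilibrium with the lactol frees the C21 hydroxyl.

Step 26
Reactants: 42 [(4R,5S)-2,2-dimethyl-5-(prop-2-en-1-yl)-1,3-dioxolan-4-yl]methanol; 43 2-(triphenyl-λ5-phosphanylidene)propanal
Product: 45 (2E)-3-[(4R,5S)-2,2-dimethyl-5-(prop-2-en-1-yl)-1,3-dioxolan-4-yl]-2-methylprop-2-enal, via dioxolane aldehyde 44 (not isolated)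
Conditions: Dess–Martin periodinane, NaHCO3, CH2Cl2, 0 °C to rt; filtered; then 43, toluene, 80 °C
Reagents that add atoms: none
Why: Oxidation then Wittig reaction with the stabilised formyl ylide gives the (E)-2-methyl enal (C20=C21) under base-free conditions that keep the α-alkoxy centre intact.

Step 27
Reactants: 45 (2E)-3-[(4R,5S)-2,2-dimethyl-5-(prop-2-en-1-yl)-1,3-dioxolan-4-yl]-2-methylprop-2-enal; 46 (4S)-4-benzyl-3-propanoyl-1,3-thiazolidine-2-thione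
Product: 47 C17–C26 syn-aldol adduct (thiazolidinethione imide)
Conditions: 46, TiCl4, iPr2NEt, N-methylpyrrolidin-2-one, CH2Cl2, 0 °C; 45, −78 to 0 °C
Reagents that add atoms: none
Why: Crimmins titanium aldol under Evans-syn conditions; the (S)-auxiliary sets C18 and C19 through a non-chelated chair transition state.

Step 28
Reactants: 47 C17–C26 syn-aldol adduct
Product: 48 C17–C26 19-O-TBS imide
Conditions: TBSOTf, 2,6-lutidine, CH2Cl2, −78 to 0 °C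
Reagents that add atoms: tert-butyldimethylsilyl trifluoromethanesulfonate, CC(C)(C)[Si](C)(C)OS(=O)(=O)C(F)(F)F
Why: Silylation of the allylic alcohol blocks retro-aldol cleavage in the next steps.

Step 29
Reactants: 48 C17–C26 19-O-TBS imide
Product: 49 (2S,3S,4E)-3-[(tert-butyldimethylsilyl)oxy]-5-[(4R,5S)-2,2-dimethyl-5-(prop-2-en-1-yl)-1,3-dioxolan-4-yl]-2,4-dimethylpent-4-enal
Conditions: iBu2AlH, CH2Cl2, −78 °C; aq. potassium sodium tartrate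
Reagents that add atoms: none
Why: Reductive cleavage of the N-acyl thiazolidinethione gives the aldehyde directly.

Step 30
Reactants: 49 C17 aldehyde; 50 2-(triphenyl-λ5-phosphanylidene)acetaldehyde
Product: 51 (2E,4R,5S,6E)-5-[(tert-butyldimethylsilyl)oxy]-7-[(4R,5S)-2,2-dimethyl-5-(prop-2-en-1-yl)-1,3-dioxolan-4-yl]-4,6-dimethylhepta-2,6-dienal
Conditions: 50 (1.2 equiv), toluene, 80 °C
Reagents that add atoms: none
Why: Wittig two-carbon homologation with the stabilised ylide gives the (E)-enal (C16=C17) without epimerising C18.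

Step 31
Reactants: 51 C15–C26 enal
Product: 52 C15–C26 keto enal (C25 methyl ketone)
Conditions: PdCl2 (10 mol %), CuCl, O2 (1 atm), DMF/H2O 7:1, rt
Reagents that add atoms: water, O
Why: Tsuji–Wacker oxidation converts only the terminal alkene into the methyl ketone (Markovnikov); the enal and trisubstituted alkene are inert.

Step 32
Reactants: 52 C15–C26 keto enal; 53 (Z)-but-2-ene
Product: 54 C13–C26 homoallylic alcohol (15-OH, 14-Me syn, C13 vinyl)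
Conditions: 53, KOtBu, n-BuLi, THF, −78 to −45 °C; (−)-Ipc2BOMe; BF3·OEt2, −78 °C; 52, −78 °C; pH 7 buffer, H2O2, 0 °C
Reagents that add atoms: none
Why: Brown (Z)-crotylboration gives the syn adduct with reagent-controlled C15 and C14, the aldehyde reacting far faster than the methyl ketone at −78 °C.

Step 33
Reactants: 54 C13–C26 homoallylic alcohol
Product: 55 C13–C26 methyl ketone (15,19-bis-O-TBS)
Conditions: TBSOTf, 2,6-lutidine, CH2Cl2, −78 °C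
Reagents that add atoms: tert-butyldimethylsilyl trifluoromethanesulfonate, CC(C)(C)[Si](C)(C)OS(=O)(=O)C(F)(F)F
Why: Low-temperature silylation of the alcohol is faster than silyl enol ether formation from the ketone.

Step 34
Reactants: 55 C13–C26 methyl ketone; 39 C27 aldehyde
Product: 56 27-hydroxy-25-ketone (full carbon skeleton)
Conditions: 55, Cy2BCl, Et3N, Et2O, −78 to 0 °C; 39, −78 to −25 °C; MeOH, pH 7 buffer, H2O2, 0 °C
Reagents that add atoms: none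
Why: Boron aldol of the kinetic methyl-side enolate with 1,5-anti induction from the β-alkoxy centre C23 sets C27.

Step 35
Reactants: 56 27-hydroxy-25-ketone
Product: 57 25,27-anti diol
Conditions: Me4NBH(OAc)3, MeCN/AcOH/THF, −30 °C
Reagents that add atoms: none
Why: Evans–Saksena hydroxyl-directed reduction sets C25 anti to C27; esters and the lactone are not reduced.

Step 36
Reactants: 57 25,27-anti diol
Product: 58 ester-linked diene (25,27-bis-O-TBS)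
Conditions: TBSOTf, 2,6-lutidine, CH2Cl2, −78 to 0 °C
Reagents that add atoms: tert-butyldimethylsilyl trifluoromethanesulfonate, CC(C)(C)[Si](C)(C)OS(=O)(=O)C(F)(F)F
Why: Silylation with a hindered base avoids acetal migration from the neighbouring dioxolane.

Step 37
Reactants: 58 ester-linked diene
Product: 59 protected macrocycle with (12E)-alkene
Conditions: second-generation Grubbs catalyst [RuCl2(=CHPh)(PCy3)(H2IMes)] (20 mol %), toluene (0.5 mM), 80 °C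
Reagents that add atoms: none
Why: Ring-closing metathesis joins the two terminal alkenes; the internal alkenes are shielded by allylic branching, and the large ring favours the E isomer.

Step 38
Reactants: 59 protected macrocycle
Product: 60 CNP0335149.1
Conditions: HF (48% aq.), MeCN/THF, 0 °C to rt
Reagents that add atoms: none
Why: Global deprotection; fluoride cleaves the seven TBS ethers and the aqueous acid hydrolyses the three acetonides, while both lactones and the allylic alcohols tolerate these non-nucleophilic conditions.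

## Compound list

1 | methyl 4-oxobutanoate | COC(=O)CCC=O | starting material
2 | (E)-but-2-ene | C/C=C/C | starting material
3 | methyl (4S,5R)-4-hydroxy-5-methylhept-6-enoate | COC(=O)CC[C@H](O)[C@H](C)C=C | intermediate
4 | (5S)-5-[(2R)-but-3-en-2-yl]oxolan-2-one | C=C[C@@H](C)[C@@H]1CCC(=O)O1 | intermediate
5 | (2S)-2-[(2S)-5-oxooxolan-2-yl]propanal | O=C[C@@H](C)[C@@H]1CCC(=O)O1 | intermediate
6 | allylmagnesium bromide | C=CC[Mg]Br | starting material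
7 | (5S)-5-[(2R,3S)-3-hydroxyhex-5-en-2-yl]oxolan-2-one (C39–C46) | C=CC[C@@H]([C@@H](C)[C@@H]1CCC(=O)O1)O | intermediate
8 | (S)-β-citronellene, (3S)-3,7-dimethylocta-1,6-diene | CC(C)=CCC[C@H](C)C=C | starting material
9 | (4S)-4-methylhex-5-enal | O=CCC[C@H](C)C=C | intermediate
10 | ethyl 2-(triphenyl-λ5-phosphanylidene)propanoate | CCOC(=O)C(C)=P(c1ccccc1)(c1ccccc1)c1ccccc1 | starting material
11 | ethyl (2E,6S)-2,6-dimethylocta-2,7-dienoate | CCOC(=O)/C(C)=C/CC[C@H](C)C=C | intermediate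
12 | ethyl (2E,6S)-2,6-dimethyl-7-oxohept-2-enoate | CCOC(=O)/C(C)=C/CC[C@H](C)C=O | intermediate
13 | pent-1-en-3-one (ethyl vinyl ketone) | CCC(=O)C=C | starting material
14 | O7-dicyclohexylboryl aldolate of ethyl (2E,6S,7R,8R)-7-hydroxy-2,6,8-trimethyl-9-oxoundeca-2,10-dienoate | CCOC(=O)/C(C)=C/CC[C@H](C)[C@@H](OB(C1CCCCC1)C1CCCCC1)[C@@H](C)C(=O)C=C | intermediate
15 | ethyl (2E,6S,7R,8S,9S)-7,9-dihydroxy-2,6,8-trimethylundeca-2,10-dienoate | CCOC(=O)/C(C)=C/CC[C@H](C)[C@@H](O)[C@@H](C)[C@@H](O)C=C | intermediate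
16 | ethyl (2E,6S)-6-[(4R,5S,6S)-6-ethenyl-2,2,5-trimethyl-1,3-dioxan-4-yl]-2-methylhept-2-enoate | CCOC(=O)/C(C)=C/CC[C@H](C)[C@@H]1[C@@H](C)[C@H](C=C)OC(C)(C)O1 | intermediate
17 | bromoethene (vinyl bromide) | C=CBr | starting material
18 | B-alkyl-9-borabicyclo[3.3.1]nonane from 16 (boron on C11) | CCOC(=O)/C(C)=C/CC[C@H](C)[C@@H]1[C@@H](C)[C@H](CCB2C3CCCC2CCC3)OC(C)(C)O1 | intermediate
19 | ethyl (2E,6S)-6-[(4R,5S,6S)-6-(but-3-en-1-yl)-2,2,5-trimethyl-1,3-dioxan-4-yl]-2-methylhept-2-enoate | CCOC(=O)/C(C)=C/CC[C@H](C)[C@@H]1[C@@H](C)[C@H](CCC=C)OC(C)(C)O1 | intermediate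
20 | (2E,6S)-6-[(4R,5S,6S)-6-(but-3-en-1-yl)-2,2,5-trimethyl-1,3-dioxan-4-yl]-2-methylhept-2-enoic acid (C1–C12) | OC(=O)/C(C)=C/CC[C@H](C)[C@@H]1[C@@H](C)[C@H](CCC=C)OC(C)(C)O1 | intermediate
21 | (4R)-4-benzyl-3-propanoyl-1,3-oxazolidin-2-one | CCC(=O)N1[C@H](Cc2ccccc2)COC1=O | starting material
22 | 3-[(4-methoxybenzyl)oxy]propanal | COc1ccc(COCCC=O)cc1 | starting material
23 | (4R)-4-benzyl-3-[(2R,3S)-3-hydroxy-5-[(4-methoxybenzyl)oxy]-2-methylpentanoyl]-1,3-oxazolidin-2-one | COc1ccc(COCC[C@H](O)[C@@H](C)C(=O)N2[C@H](Cc3ccccc3)COC2=O)cc1 | intermediate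
24 | (2R,3S)-3-hydroxy-N-methoxy-5-[(4-methoxybenzyl)oxy]-N,2-dimethylpentanamide | COc1ccc(COCC[C@H](O)[C@@H](C)C(=O)N(C)OC)cc1 | intermediate
25 | (2R,3S)-3-[(tert-butyldimethylsilyl)oxy]-N-methoxy-5-[(4-methoxybenzyl)oxy]-N,2-dimethylpentanamide | COc1ccc(COCC[C@H](O[Si](C)(C)C(C)(C)C)[C@@H](C)C(=O)N(C)OC)cc1 | intermediate
26 | ethylmagnesium bromide | CC[Mg]Br | starting material
27 | (4R,5S)-5-[(tert-butyldimethylsilyl)oxy]-7-[(4-methoxybenzyl)oxy]-4-methylheptan-3-one (C27–C32) | COc1ccc(COCC[C@H](O[Si](C)(C)C(C)(C)C)[C@@H](C)C(=O)CC)cc1 | intermediate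
28 | tert-butyl 2-[(4R,6S)-6-formyl-2,2-dimethyl-1,3-dioxan-4-yl]acetate | O=C[C@@H]1C[C@H](CC(=O)OC(C)(C)C)OC(C)(C)O1 | starting material
29 | methyltriphenylphosphonium bromide | C[P+](c1ccccc1)(c1ccccc1)c1ccccc1.[Br-] | starting material
30 | tert-butyl 2-[(4R,6S)-6-ethenyl-2,2-dimethyl-1,3-dioxan-4-yl]acetate | C=C[C@@H]1C[C@H](CC(=O)OC(C)(C)C)OC(C)(C)O1 | intermediate
31 | 2-[(4R,6S)-6-ethenyl-2,2-dimethyl-1,3-dioxan-4-yl]acetaldehyde (C33–C38) | C=C[C@@H]1C[C@H](CC=O)OC(C)(C)O1 | intermediate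
32 | C27–C38 aldol adduct: 27-O-PMB, 29-O-TBS, 30-Me, 31-oxo, 32-Me, 33-OH, 35,37-O-isopropylidene, C37 vinyl | COc1ccc(COCC[C@H](O[Si](C)(C)C(C)(C)C)[C@@H](C)C(=O)[C@@H](C)[C@H](O)C[C@H]2C[C@@H](C=C)OC(C)(C)O2)cc1 | intermediate
33 | C27–C38 31,33-anti diol (otherwise as 32) | COc1ccc(COCC[C@H](O[Si](C)(C)C(C)(C)C)[C@@H](C)[C@@H](O)[C@@H](C)[C@H](O)C[C@H]2C[C@@H](C=C)OC(C)(C)O2)cc1 | intermediate
34 | C27–C38 29,31,33-tris-O-TBS ether (27-O-PMB, 35,37-acetonide, C37 vinyl) | COc1ccc(COCC[C@H](O[Si](C)(C)C(C)(C)C)[C@@H](C)[C@@H](O[Si](C)(C)C(C)(C)C)[C@@H](C)[C@H](O[Si](C)(C)C(C)(C)C)C[C@H]2C[C@@H](C=C)OC(C)(C)O2)cc1 | intermediate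
35 | C27–C46 alcohol: as 34 with (38E)-alkene to the lactone side chain, free 41-OH | COc1ccc(COCC[C@H](O[Si](C)(C)C(C)(C)C)[C@@H](C)[C@@H](O[Si](C)(C)C(C)(C)C)[C@@H](C)[C@H](O[Si](C)(C)C(C)(C)C)C[C@H]2C[C@@H](/C=C/C[C@@H]([C@@H](C)[C@@H]3CCC(=O)O3)O)OC(C)(C)O2)cc1 | intermediate
36 | mixed anhydride of acid 20 with 2,4,6-trichlorobenzoic acid | O=C(OC(=O)c1c(Cl)cc(Cl)cc1Cl)/C(C)=C/CC[C@H](C)[C@@H]1[C@@H](C)[C@H](CCC=C)OC(C)(C)O1 | intermediate
37 | O41 ester of 35 with acid 20 (27-O-PMB) | COc1ccc(COCC[C@H](O[Si](C)(C)C(C)(C)C)[C@@H](C)[C@@H](O[Si](C)(C)C(C)(C)C)[C@@H](C)[C@H](O[Si](C)(C)C(C)(C)C)C[C@H]2C[C@@H](/C=C/C[C@@H]([C@@H](C)[C@@H]3CCC(=O)O3)OC(=O)/C(C)=C/CC[C@H](C)[C@@H]3[C@@H](C)[C@H](CCC=C)OC(C)(C)O3)OC(C)(C)O2)cc1 | intermediate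
38 | C27 primary alcohol from 37 | OCC[C@H](O[Si](C)(C)C(C)(C)C)[C@@H](C)[C@@H](O[Si](C)(C)C(C)(C)C)[C@@H](C)[C@H](O[Si](C)(C)C(C)(C)C)C[C@H]1C[C@@H](/C=C/C[C@@H]([C@@H](C)[C@@H]2CCC(=O)O2)OC(=O)/C(C)=C/CC[C@H](C)[C@@H]2[C@@H](C)[C@H](CCC=C)OC(C)(C)O2)OC(C)(C)O1 | intermediate
39 | C27 aldehyde (C27–C46 with the C1–C12 acyl group on O41) | O=CC[C@H](O[Si](C)(C)C(C)(C)C)[C@@H](C)[C@@H](O[Si](C)(C)C(C)(C)C)[C@@H](C)[C@H](O[Si](C)(C)C(C)(C)C)C[C@H]1C[C@@H](/C=C/C[C@@H]([C@@H](C)[C@@H]2CCC(=O)O2)OC(=O)/C(C)=C/CC[C@H](C)[C@@H]2[C@@H](C)[C@H](CCC=C)OC(C)(C)O2)OC(C)(C)O1 | intermediate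
40 | 2-deoxy-D-ribose (2-deoxy-D-erythro-pentopyranose) | OC1C[C@H](O)[C@H](O)CO1 | starting material
41 | 3,4-O-isopropylidene-2-deoxy-D-erythro-pentopyranose | OC1C[C@@H]2OC(C)(C)O[C@@H]2CO1 | intermediate
42 | [(4R,5S)-2,2-dimethyl-5-(prop-2-en-1-yl)-1,3-dioxolan-4-yl]methanol | C=CC[C@@H]1OC(C)(C)O[C@@H]1CO | intermediate
43 | 2-(triphenyl-λ5-phosphanylidene)propanal | CC(C=O)=P(c1ccccc1)(c1ccccc1)c1ccccc1 | starting material
44 | (4S,5S)-2,2-dimethyl-5-(prop-2-en-1-yl)-1,3-dioxolane-4-carbaldehyde | C=CC[C@@H]1OC(C)(C)O[C@@H]1C=O | intermediate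
45 | (2E)-3-[(4R,5S)-2,2-dimethyl-5-(prop-2-en-1-yl)-1,3-dioxolan-4-yl]-2-methylprop-2-enal (C19–C26) | C=CC[C@@H]1OC(C)(C)O[C@@H]1/C=C(\C)C=O | intermediate
46 | (4S)-4-benzyl-3-propanoyl-1,3-thiazolidine-2-thione | CCC(=O)N1[C@@H](Cc2ccccc2)CSC1=S | starting material
47 | (4S)-4-benzyl-3-[(2S,3S,4E)-5-[(4R,5S)-2,2-dimethyl-5-(prop-2-en-1-yl)-1,3-dioxolan-4-yl]-3-hydroxy-2,4-dimethylpent-4-enoyl]-1,3-thiazolidine-2-thione | C=CC[C@@H]1OC(C)(C)O[C@@H]1/C=C(\C)[C@@H](O)[C@H](C)C(=O)N1[C@@H](Cc2ccccc2)CSC1=S | intermediate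
48 | 3-O-TBS ether of 47 | C=CC[C@@H]1OC(C)(C)O[C@@H]1/C=C(\C)[C@@H](O[Si](C)(C)C(C)(C)C)[C@H](C)C(=O)N1[C@@H](Cc2ccccc2)CSC1=S | intermediate
49 | (2S,3S,4E)-3-[(tert-butyldimethylsilyl)oxy]-5-[(4R,5S)-2,2-dimethyl-5-(prop-2-en-1-yl)-1,3-dioxolan-4-yl]-2,4-dimethylpent-4-enal | C=CC[C@@H]1OC(C)(C)O[C@@H]1/C=C(\C)[C@@H](O[Si](C)(C)C(C)(C)C)[C@H](C)C=O | intermediate
50 | 2-(triphenyl-λ5-phosphanylidene)acetaldehyde | O=CC=P(c1ccccc1)(c1ccccc1)c1ccccc1 | starting material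
51 | (2E,4R,5S,6E)-5-[(tert-butyldimethylsilyl)oxy]-7-[(4R,5S)-2,2-dimethyl-5-(prop-2-en-1-yl)-1,3-dioxolan-4-yl]-4,6-dimethylhepta-2,6-dienal | C=CC[C@@H]1OC(C)(C)O[C@@H]1/C=C(\C)[C@@H](O[Si](C)(C)C(C)(C)C)[C@H](C)/C=C/C=O | intermediate
52 | keto enal: as 51 with 2-oxopropyl in place of allyl on the dioxolane (C25 ketone) | CC(=O)C[C@@H]1OC(C)(C)O[C@@H]1/C=C(\C)[C@@H](O[Si](C)(C)C(C)(C)C)[C@H](C)/C=C/C=O | intermediate
53 | (Z)-but-2-ene | C/C=C\C | starting material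
54 | C13–C26 alcohol: C13 vinyl, 14-Me, 15-OH, (16E), 18-Me, 19-O-TBS, (20E)-20-Me, 22,23-O-isopropylidene, 25-oxo | CC(=O)C[C@@H]1OC(C)(C)O[C@@H]1/C=C(\C)[C@@H](O[Si](C)(C)C(C)(C)C)[C@H](C)/C=C/[C@@H](O)[C@H](C)C=C | intermediate
55 | C13–C26 methyl ketone, 15,19-bis-O-TBS (otherwise as 54) | CC(=O)C[C@@H]1OC(C)(C)O[C@@H]1/C=C(\C)[C@@H](O[Si](C)(C)C(C)(C)C)[C@H](C)/C=C/[C@@H](O[Si](C)(C)C(C)(C)C)[C@H](C)C=C | intermediate
56 | aldol adduct: C13–C46 chain with 25-oxo, 27-OH, O41 acylated by the C1–C12 acid; TBS on O15, O19, O29, O31, O33; acetonides on O7/O9, O22/O23, O35/O37 | C=C[C@@H](C)[C@H](O[Si](C)(C)C(C)(C)C)/C=C/[C@@H](C)[C@H](O[Si](C)(C)C(C)(C)C)/C(C)=C/[C@H]1OC(C)(C)O[C@H]1CC(=O)C[C@H](O)C[C@H](O[Si](C)(C)C(C)(C)C)[C@@H](C)[C@@H](O[Si](C)(C)C(C)(C)C)[C@@H](C)[C@H](O[Si](C)(C)C(C)(C)C)C[C@H]2C[C@@H](/C=C/C[C@@H]([C@@H](C)[C@@H]3CCC(=O)O3)OC(=O)/C(C)=C/CC[C@H](C)[C@@H]3[C@@H](C)[C@H](CCC=C)OC(C)(C)O3)OC(C)(C)O2 | intermediate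
57 | 25,27-anti diol (otherwise as 56) | C=C[C@@H](C)[C@H](O[Si](C)(C)C(C)(C)C)/C=C/[C@@H](C)[C@H](O[Si](C)(C)C(C)(C)C)/C(C)=C/[C@H]1OC(C)(C)O[C@H]1C[C@@H](O)C[C@H](O)C[C@H](O[Si](C)(C)C(C)(C)C)[C@@H](C)[C@@H](O[Si](C)(C)C(C)(C)C)[C@@H](C)[C@H](O[Si](C)(C)C(C)(C)C)C[C@H]2C[C@@H](/C=C/C[C@@H]([C@@H](C)[C@@H]3CCC(=O)O3)OC(=O)/C(C)=C/CC[C@H](C)[C@@H]3[C@@H](C)[C@H](CCC=C)OC(C)(C)O3)OC(C)(C)O2 | intermediate
58 | ester-linked diene: as 57 with O25 and O27 as TBS ethers (seven TBS, three acetonides, C12 and C13 terminal alkenes) | C=C[C@@H](C)[C@H](O[Si](C)(C)C(C)(C)C)/C=C/[C@@H](C)[C@H](O[Si](C)(C)C(C)(C)C)/C(C)=C/[C@H]1OC(C)(C)O[C@H]1C[C@@H](O[Si](C)(C)C(C)(C)C)C[C@H](O[Si](C)(C)C(C)(C)C)C[C@H](O[Si](C)(C)C(C)(C)C)[C@@H](C)[C@@H](O[Si](C)(C)C(C)(C)C)[C@@H](C)[C@H](O[Si](C)(C)C(C)(C)C)C[C@H]2C[C@@H](/C=C/C[C@@H]([C@@H](C)[C@@H]3CCC(=O)O3)OC(=O)/C(C)=C/CC[C@H](C)[C@@H]3[C@@H](C)[C@H](CCC=C)OC(C)(C)O3)OC(C)(C)O2 | intermediate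
59 | protected macrocycle: 42-membered lactone with (2E,12E,16E,20E,38E)-alkenes; TBS on O15, O19, O25, O27, O29, O31, O33; acetonides on O7/O9, O22/O23, O35/O37 | C/C1=C\CC[C@H](C)[C@@H]3[C@@H](C)[C@H](CC/C=C/[C@@H](C)[C@H](O[Si](C)(C)C(C)(C)C)/C=C/[C@@H](C)[C@H](O[Si](C)(C)C(C)(C)C)/C(C)=C/[C@H]4OC(C)(C)O[C@H]4C[C@@H](O[Si](C)(C)C(C)(C)C)C[C@H](O[Si](C)(C)C(C)(C)C)C[C@H](O[Si](C)(C)C(C)(C)C)[C@@H](C)[C@@H](O[Si](C)(C)C(C)(C)C)[C@@H](C)[C@H](O[Si](C)(C)C(C)(C)C)C[C@H]5C[C@@H](/C=C/C[C@@H]([C@@H](C)[C@@H]2CCC(=O)O2)OC1=O)OC(C)(C)O5)OC(C)(C)O3 | intermediate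
60 | CNP0335149.1: (2E,6S,7R,8S,9S,12E,14R,15R,16E,18R,19S,20E,22R,23S,25S,27S,29S,30R,31R,32S,33R,35R,37S,38E,41S)-42-membered macrolide with 13 free hydroxyls and a (1S)-1-[(2S)-5-oxooxolan-2-yl]ethyl group on C41 | C/C1=C\CC[C@H](C)[C@@H](O)[C@@H](C)[C@@H](O)CC/C=C/[C@@H](C)[C@H](O)/C=C/[C@@H](C)[C@H](O)/C(C)=C/[C@@H](O)[C@@H](O)C[C@@H](O)C[C@H](O)C[C@H](O)[C@@H](C)[C@@H](O)[C@@H](C)[C@H](O)C[C@H](O)C[C@H](O)/C=C/C[C@@H]([C@@H](C)[C@@H]2CCC(=O)O2)OC1=O | target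

## Summary

Total step count: 38.

Longest linear sequence: 16 steps (steps 11–14, 17–23, 34–38, from 21 and 22 to 60).

Steps most likely to fail:

**Step 37 (macrocyclic ring-closing metathesis).** The risks are oligomers, Z isomer, or participation of the C38=C39 alkene. The fallback closes the ring by macrolactonisation; it sets out from 35 and comes back at 59. Et3SiCl/imidazole converts 35 into the O41 triethylsilyl ether F8. DDQ then gives the C27 alcohol F9, and Dess–Martin oxidation gives the C27 aldehyde F10. The boron aldol with 55, Me4NBH(OAc)3 reduction and TBSOTf (as in steps 34–36) give in turn the hydroxy ketone F11, the anti diol F12 and the bis-silyl ether F13. Cross-metathesis of the C13 vinyl group of F13 with an excess of acid 20 (second-generation Hoveyda–Grubbs catalyst, CH2Cl2, 40 °C) forms C12=C13 intermolecularly and gives the seco acid silyl ether F14. HF·pyridine/pyridine in THF at 0 °C removes only the triethylsilyl group to give the seco hydroxy acid F15. Yamaguchi macrolactonisation (2,4,6-trichlorobenzoyl chloride, Et3N, THF; slow addition to DMAP in toluene) then gives 59.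

**Step 34 (1,5-anti aldol union).** Induction from a dioxolane β-oxygen is less secure than from a benzyl-type ether. The fallback sets out from 56 (obtained as a C27 epimer mixture) and comes back at 56. MsCl/Et3N, then DBU, dehydrates the mixture to the (25-oxo,26E)-enone F6. Catalyst-controlled conjugate borylation (CuCl, NaOtBu, a Josiphos-type bisphosphine whose antipode is chosen by screening, B2pin2, MeOH, THF) installs boron at C27 and gives the β-boryl ketone F7. NaBO3·4H2O in THF/H2O oxidises the C–B bond with retention to return 56 as a single C27 epimer.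

**Step 7 (vinyl-ketone aldol with in situ reduction).** Felkin control from an α-methyl aldehyde without a β-heteroatom may be modest, and the vinyl ketone can polymerise. The fallback sets out from 12 and comes back at 19. Reagent-controlled Brown (E)-crotylboration (2, KOtBu, n-BuLi, (−)-Ipc2BOMe, BF3·OEt2) gives the anti homoallylic alcohol F1. Boc2O/DMAP gives the tert-butyl carbonate F2. IBr in toluene at −85 °C gives the syn iodo carbonate F3. K2CO3 in EtOH gives the epoxy alcohol F4. Allylmagnesium bromide 6 with catalytic CuI in THF at −40 °C opens the epoxide at C10 to the butenyl diol F5. 2,2-Dimethoxypropane/PPTS then gives 19.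

Further compounds
F1 | step 7 | ethyl (2E,6S,7R,8S)-7-hydroxy-2,6,8-trimethyldeca-2,9-dienoate | CCOC(=O)/C(C)=C/CC[C@H](C)[C@@H](O)[C@@H](C)C=C
F2 | step 7 | tert-butyl carbonate of F1 (on O7) | CCOC(=O)/C(C)=C/CC[C@H](C)[C@@H](OC(=O)OC(C)(C)C)[C@@H](C)C=C
F3 | step 7 | cyclic iodo carbonate: 1,3-dioxan-2-one bridging O7 and O9 with 5-methyl and 6-iodomethyl | CCOC(=O)/C(C)=C/CC[C@H](C)[C@@H]1[C@@H](C)[C@H](CI)OC(=O)O1
F4 | step 7 | epoxy alcohol: 7-OH with C9–C10 oxirane | CCOC(=O)/C(C)=C/CC[C@H](C)[C@@H](O)[C@@H](C)[C@@H]1CO1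
F5 | step 7 | ethyl (2E,6S,7R,8S,9S)-7,9-dihydroxy-2,6,8-trimethyltrideca-2,12-dienoate | CCOC(=O)/C(C)=C/CC[C@H](C)[C@@H](O)[C@@H](C)[C@@H](O)CCC=C
F6 | step 34 | (25-oxo,26E)-enone from dehydration of 56 | C=C[C@@H](C)[C@H](O[Si](C)(C)C(C)(C)C)/C=C/[C@@H](C)[C@H](O[Si](C)(C)C(C)(C)C)/C(C)=C/[C@H]1OC(C)(C)O[C@H]1CC(=O)/C=C/C[C@H](O[Si](C)(C)C(C)(C)C)[C@@H](C)[C@@H](O[Si](C)(C)C(C)(C)C)[C@@H](C)[C@H](O[Si](C)(C)C(C)(C)C)C[C@H]2C[C@@H](/C=C/C[C@@H]([C@@H](C)[C@@H]3CCC(=O)O3)OC(=O)/C(C)=C/CC[C@H](C)[C@@H]3[C@@H](C)[C@H](CCC=C)OC(C)(C)O3)OC(C)(C)O2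
F7 | step 34 | 27-(pinacolatoboryl)-25-ketone | C=C[C@@H](C)[C@H](O[Si](C)(C)C(C)(C)C)/C=C/[C@@H](C)[C@H](O[Si](C)(C)C(C)(C)C)/C(C)=C/[C@H]1OC(C)(C)O[C@H]1CC(=O)C[C@H](B4OC(C)(C)C(C)(C)O4)C[C@H](O[Si](C)(C)C(C)(C)C)[C@@H](C)[C@@H](O[Si](C)(C)C(C)(C)C)[C@@H](C)[C@H](O[Si](C)(C)C(C)(C)C)C[C@H]2C[C@@H](/C=C/C[C@@H]([C@@H](C)[C@@H]3CCC(=O)O3)OC(=O)/C(C)=C/CC[C@H](C)[C@@H]3[C@@H](C)[C@H](CCC=C)OC(C)(C)O3)OC(C)(C)O2
F8 | step 37 | O41 triethylsilyl ether of 35 | COc1ccc(COCC[C@H](O[Si](C)(C)C(C)(C)C)[C@@H](C)[C@@H](O[Si](C)(C)C(C)(C)C)[C@@H](C)[C@H](O[Si](C)(C)C(C)(C)C)C[C@H]2C[C@@H](/C=C/C[C@@H]([C@@H](C)[C@@H]3CCC(=O)O3)O[Si](CC)(CC)CC)OC(C)(C)O2)cc1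
F9 | step 37 | C27 alcohol with O41 triethylsilyl ether | OCC[C@H](O[Si](C)(C)C(C)(C)C)[C@@H](C)[C@@H](O[Si](C)(C)C(C)(C)C)[C@@H](C)[C@H](O[Si](C)(C)C(C)(C)C)C[C@H]1C[C@@H](/C=C/C[C@@H]([C@@H](C)[C@@H]2CCC(=O)O2)O[Si](CC)(CC)CC)OC(C)(C)O1
F10 | step 37 | C27 aldehyde with O41 triethylsilyl ether | O=CC[C@H](O[Si](C)(C)C(C)(C)C)[C@@H](C)[C@@H](O[Si](C)(C)C(C)(C)C)[C@@H](C)[C@H](O[Si](C)(C)C(C)(C)C)C[C@H]1C[C@@H](/C=C/C[C@@H]([C@@H](C)[C@@H]2CCC(=O)O2)O[Si](CC)(CC)CC)OC(C)(C)O1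
F11 | step 37 | C13–C46 27-hydroxy-25-ketone with O41 triethylsilyl ether | C=C[C@@H](C)[C@H](O[Si](C)(C)C(C)(C)C)/C=C/[C@@H](C)[C@H](O[Si](C)(C)C(C)(C)C)/C(C)=C/[C@H]1OC(C)(C)O[C@H]1CC(=O)C[C@H](O)C[C@H](O[Si](C)(C)C(C)(C)C)[C@@H](C)[C@@H](O[Si](C)(C)C(C)(C)C)[C@@H](C)[C@H](O[Si](C)(C)C(C)(C)C)C[C@H]2C[C@@H](/C=C/C[C@@H]([C@@H](C)[C@@H]3CCC(=O)O3)O[Si](CC)(CC)CC)OC(C)(C)O2
F12 | step 37 | C13–C46 25,27-anti diol with O41 triethylsilyl ether | C=C[C@@H](C)[C@H](O[Si](C)(C)C(C)(C)C)/C=C/[C@@H](C)[C@H](O[Si](C)(C)C(C)(C)C)/C(C)=C/[C@H]1OC(C)(C)O[C@H]1C[C@@H](O)C[C@H](O)C[C@H](O[Si](C)(C)C(C)(C)C)[C@@H](C)[C@@H](O[Si](C)(C)C(C)(C)C)[C@@H](C)[C@H](O[Si](C)(C)C(C)(C)C)C[C@H]2C[C@@H](/C=C/C[C@@H]([C@@H](C)[C@@H]3CCC(=O)O3)O[Si](CC)(CC)CC)OC(C)(C)O2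
F13 | step 37 | C13–C46 fragment with seven TBS ethers and O41 triethylsilyl ether | C=C[C@@H](C)[C@H](O[Si](C)(C)C(C)(C)C)/C=C/[C@@H](C)[C@H](O[Si](C)(C)C(C)(C)C)/C(C)=C/[C@H]1OC(C)(C)O[C@H]1C[C@@H](O[Si](C)(C)C(C)(C)C)C[C@H](O[Si](C)(C)C(C)(C)C)C[C@H](O[Si](C)(C)C(C)(C)C)[C@@H](C)[C@@H](O[Si](C)(C)C(C)(C)C)[C@@H](C)[C@H](O[Si](C)(C)C(C)(C)C)C[C@H]2C[C@@H](/C=C/C[C@@H]([C@@H](C)[C@@H]3CCC(=O)O3)O[Si](CC)(CC)CC)OC(C)(C)O2
F14 | step 37 | C1–C46 seco acid with (12E)-alkene and O41 triethylsilyl ether | OC(=O)/C(C)=C/CC[C@H](C)[C@@H]1[C@@H](C)[C@H](CC/C=C/[C@@H](C)[C@H](O[Si](C)(C)C(C)(C)C)/C=C/[C@@H](C)[C@H](O[Si](C)(C)C(C)(C)C)/C(C)=C/[C@H]2OC(C)(C)O[C@H]2C[C@@H](O[Si](C)(C)C(C)(C)C)C[C@H](O[Si](C)(C)C(C)(C)C)C[C@H](O[Si](C)(C)C(C)(C)C)[C@@H](C)[C@@H](O[Si](C)(C)C(C)(C)C)[C@@H](C)[C@H](O[Si](C)(C)C(C)(C)C)C[C@H]3C[C@@H](/C=C/C[C@@H]([C@@H](C)[C@@H]4CCC(=O)O4)O[Si](CC)(CC)CC)OC(C)(C)O3)OC(C)(C)O1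
F15 | step 37 | C1–C46 seco hydroxy acid (free 41-OH) | OC(=O)/C(C)=C/CC[C@H](C)[C@@H]1[C@@H](C)[C@H](CC/C=C/[C@@H](C)[C@H](O[Si](C)(C)C(C)(C)C)/C=C/[C@@H](C)[C@H](O[Si](C)(C)C(C)(C)C)/C(C)=C/[C@H]2OC(C)(C)O[C@H]2C[C@@H](O[Si](C)(C)C(C)(C)C)C[C@H](O[Si](C)(C)C(C)(C)C)C[C@H](O[Si](C)(C)C(C)(C)C)[C@@H](C)[C@@H](O[Si](C)(C)C(C)(C)C)[C@@H](C)[C@H](O[Si](C)(C)C(C)(C)C)C[C@H]3C[C@@H](/C=C/C[C@@H]([C@@H](C)[C@@H]4CCC(=O)O4)O)OC(C)(C)O3)OC(C)(C)O1
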